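**Plan**

1. Retrosynthetic cuts, in order: the C6–O ester bond (acid 28); the O–C10 bond of the furanone, opened across the ring to a ten-membered 1,3-diketone (C1, C3); that diketone back to an isoxazole (C1=N, C3–O); C7–C8 together with the lactone O–C12 bond (allylchromium macrocyclisation); then C11–C13, C6–C7 and the isoxazole bonds, down to crotonaldehyde, nitromethane, enynol 6, methyl propiolate and formaldehyde.
2. Forward: a (3+2) cycloaddition makes the isoxazole, which serves as masked C1/C3 diketone and as a rigid turn; alkynylation at C6 and hydroalumination/hydroxymethylation give the allyl bromide; the C1–C10 carbocycle and the lactone ring close in one allylation at C7–C8; the isoxazole is opened; the furanone ring (O, C3, C2, C1, C10) is closed; desilylation and esterification finish.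
3. Enabling feature: C1 and C3 are the carbonyls of a β-diketone inside the C1–C10 ring and C10 is its only α′-CH, so the enol oxygen on C3 lies 1,5 to C10. Joining them forms the furanone ring and the 11-oxabicyclo[6.2.1]undecane core at once and creates the quaternary C10.
4. Stereochemistry: C6 by ligand-controlled alkynylation; C7 and C8 by the chair allylation (E-allyl unit gives the trans-lactone) under control of C6 and the ring; C10 in the key step (outer-face bromination, inversion by the inner-face oxygen); the epoxy acid by Sharpless epoxidation. The early C10 centre is only a placeholder.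

Key step: step 12

Numbering: germacrane numbering of the target is used throughout (C1 ketone, C2, C3 enol-ether carbon, C4=C5, C6 acyloxy, C7, C8 lactone oxygen, C9, C10 quaternary, C11/C12/C13 lactone α-carbon, carbonyl and methylene, C14 and C15 the methyls on C10 and C4).
Abbreviation: Isx = 3-[(2R)-4,4-dimethoxybutan-2-yl]-1,2-oxazol-5-yl.
Assumption: the sense of induction in step 5 is taken from reported alkynylations with the zinc–ProPhenol catalyst ((S,S)-ligand for the 6R carbinol); if the catalyst delivers the other face, the (R,R)-ligand is used instead.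

**Step 1**
Reactants: 1 (E)-but-2-enal; 2 nitromethane
Product: 4 (2R)-4,4-dimethoxy-2-methyl-1-nitrobutane, via (3R)-3-methyl-4-nitrobutanal 3 (not isolated)
Conditions: (S)-α,α-diphenylprolinol trimethylsilyl ether (10 mol %), PhCO2H (20 mol %), MeOH, rt; then HC(OMe)3, TsOH (cat.), rt
Reagents that add atoms: trimethyl orthoformate, COC(OC)OC
Why: Iminium-ion Michael addition of nitromethane under diarylprolinol silyl ether catalysis, the shielded face of the iminium ion fixing C10 as one enantiomer (a placeholder that keeps later intermediates single diastereomers), followed by acid-catalysed acetalisation that masks the future C8 aldehyde.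

**Step 2**
Reactants: 4 (2R)-4,4-dimethoxy-2-methyl-1-nitrobutane
Product: 5 (2R)-4,4-dimethoxy-2-methylbutanal oxime
Conditions: BnBr, KOH, n-Bu4NI (cat.), THF, rt
Reagents that add atoms: none
Why: O-benzylation of the nitronate and loss of benzaldehyde from the O-benzyl nitronate should give the aldoxime without touching the adjacent stereocentre (nitroalkane-to-oxime conversion).

**Step 3**
Reactants: 5 (2R)-4,4-dimethoxy-2-methylbutanal oxime; 6 (2Z)-3-methylpent-2-en-4-yn-1-ol
Product: 8 (2Z)-3-(Isx)but-2-en-1-ol, via (2R)-4,4-dimethoxy-2-methylbutanenitrile oxide 7 (not isolated)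
Conditions: PhI(OAc)2, TFA (cat.), MeOH, 0 °C to rt
Reagents that add atoms: none
Why: Trivalent iodine oxidises the aldoxime to the nitrile oxide, whose Huisgen (3+2) cycloaddition with the terminal alkyne places oxygen on the substituted alkyne carbon (C3) and gives the 3,5-disubstituted isoxazole that masks the C1/C3 diketone.

**Step 4**
Reactants: 8 (2Z)-3-(Isx)but-2-en-1-ol
Product: 9 (2Z)-3-(Isx)but-2-enal
Conditions: MnO2, CH2Cl2, rt
Reagents that add atoms: none
Why: MnO2 oxidises the allylic alcohol chemoselectively and should leave the Z double bond, the acetal and the isoxazole untouched.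

**Step 5**
Reactants: 9 (2Z)-3-(Isx)but-2-enal; 10 methyl prop-2-ynoate
Product: 11 methyl (4R,5Z)-4-hydroxy-6-(Isx)hept-5-en-2-ynoate
Conditions: Me2Zn, (S,S)-ProPhenol (20 mol %), Ph3PO (40 mol %), toluene, 4 °C
Reagents that add atoms: none
Why: Zinc–ProPhenol-catalysed enantioselective alkynylation of an α,β-unsaturated aldehyde with methyl propiolate sets C6 by ligand control.

**Step 6**
Reactants: 11 methyl (4R,5Z)-4-hydroxy-6-(Isx)hept-5-en-2-ynoate
Product: 12 methyl (4R,5Z)-4-[(tert-butyldimethylsilyl)oxy]-6-(Isx)hept-5-en-2-ynoate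
Conditions: TBSCl, imidazole, DMF, rt
Reagents that add atoms: tert-butyldimethylsilyl chloride, CC(C)(C)[Si](C)(C)Cl
Why: Standard silylation of the secondary alcohol, with the chloride and imidazole chosen over a silyl triflate so that the dimethyl acetal is spared.

**Step 7**
Reactants: 12 methyl (4R,5Z)-4-[(tert-butyldimethylsilyl)oxy]-6-(Isx)hept-5-en-2-ynoate; 13 formaldehyde
Product: 15 methyl (2Z,4R,5Z)-4-[(tert-butyldimethylsilyl)oxy]-2-(hydroxymethyl)-6-(Isx)hepta-2,5-dienoate, via α-alumino acrylate 14 (not isolated)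
Conditions: i-Bu2AlH, HMPA, THF, 0 °C; then CH2O (gas from cracked paraformaldehyde), −20 to 0 °C; Rochelle salt work-up
Reagents that add atoms: none
Why: Conjugate syn-hydroalumination of the ynoate gives the α-alumino acrylate with H and Al cis, and hydroxymethylation with retention leaves C6 cis to the ester, the geometry needed for an anti-selective allylation.

**Step 8**
Reactants: 15 methyl (2Z,4R,5Z)-4-[(tert-butyldimethylsilyl)oxy]-2-(hydroxymethyl)-6-(Isx)hepta-2,5-dienoate
Product: 16 methyl (2E,4R,5Z)-2-(bromomethyl)-4-[(tert-butyldimethylsilyl)oxy]-6-(Isx)hepta-2,5-dienoate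
Conditions: CBr4, PPh3, CH2Cl2, 0 °C
Reagents that add atoms: carbon tetrabromide, BrC(Br)(Br)Br
Why: Appel bromination of the primary allylic alcohol by SN2 displacement of the oxyphosphonium ion, run cold so that the 2-(bromomethyl)acrylate does not equilibrate its double-bond geometry.

**Step 9**
Reactants: 16 methyl (2E,4R,5Z)-2-(bromomethyl)-4-[(tert-butyldimethylsilyl)oxy]-6-(Isx)hepta-2,5-dienoate
Product: 17 methyl (2E,4R,5Z)-2-(bromomethyl)-4-[(tert-butyldimethylsilyl)oxy]-6-{3-[(2R)-4-oxobutan-2-yl]-1,2-oxazol-5-yl}hepta-2,5-dienoate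
Conditions: LiBF4, MeCN/H2O (50:1), rt
Reagents that add atoms: water, O
Why: Mild Lewis-acid-promoted acetal hydrolysis should release the C8 aldehyde without touching the allylic bromide or the silyl ether.

**Step 10**
Reactants: 17 methyl (2E,4R,5Z)-2-(bromomethyl)-4-[(tert-butyldimethylsilyl)oxy]-6-{3-[(2R)-4-oxobutan-2-yl]-1,2-oxazol-5-yl}hepta-2,5-dienoate
Product: 19 isoxazole-bridged macrolactone (C1–C10 carbocycle with C1 and C3 as C-3 and C-5 of the 1,2-oxazole; 4Z; 6-OTBS; trans 8,12-lactone with 11(13)-methylene; C6 C7 C8 as in the target; 10R), via macrocyclic hydroxy ester 18 (not isolated)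
Conditions: CrCl2 (8 equiv), THF, 2 mM, syringe-pump addition, rt; then CSA (cat.), CH2Cl2, rt
Reagents that add atoms: none
Why: Divalent chromium turns the allylic bromide into an allylchromium species that adds through C7 to the tethered aldehyde in a chair Zimmerman–Traxler transition state (Nozaki–Hiyama-type Barbier macrocyclisation), the E-allyl unit giving the anti adduct and hence the trans-fused lactone after acid-catalysed acyl transfer, while the C6 silyloxy centre and the rigid isoxazole turn should select the C7 face.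

**Step 11**
Reactants: 19 isoxazole-bridged macrolactone
Product: 21 macrocyclic 1,3-diketone (C1 and C3 ketones; 4Z; 6-OTBS; trans 8,12-lactone; C10–H epimerisable), via β-amino enone 20 (not isolated)
Conditions: Mo(CO)6, MeCN/H2O (15:1), 80 °C; then 5% aq. oxalic acid, THF, rt
Reagents that add atoms: water, O
Why: Zerovalent molybdenum cleaves the isoxazole N–O bond reductively to the β-amino enone, and mild aqueous acid hydrolyses it to the 1,3-diketone without disturbing the silyl ether or the methylene lactone.

**Step 12**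
Reactants: 21 macrocyclic 1,3-diketone
Product: 24 6-O-TBS furanone (target skeleton with OTBS at C6; 10R), via bis(trimethylsilyl) dienol ether 22 (not isolated), via (10S)-10-bromo silyl enol ether 23 (not isolated)
Conditions: TMSOTf (3 equiv), Et3N (4 equiv), CH2Cl2, 0 °C; pentane filtration, then NBS, THF, −78 °C; then n-Bu4NF (1.0 equiv), −78 to 0 °C
Reagents that add atoms: none
Why: Double silylation gives the 1,3-bis(silyloxy)diene 22 (C10 is the only α′-CH), NBS attacks its terminal carbon C10, and fluoride then frees the diketone enolate, whose C3 oxygen displaces the tertiary α-keto bromide across the ring. The closest known reaction type is γ-halogenation of a β-diketone through its bis(silyl) dienol ether followed by base-induced O-alkylation of the 4-halo-1,3-diketone to a 3(2H)-furanone. The furanone ring (O, C3, C2, C1, C10) closes in a 5-exo-tet mode through the in-plane oxygen lone pair, and this closure also completes the 11-oxabicyclo[6.2.1]undecane core. C10 is set by the macrocycle: bromine should enter from the outer face of the C1=C10 enol ether and the transannular oxygen can only come from the inner face, with inversion, so the (10S)-bromide should give the (10R)-ether. The step needs halogenation at C10 and not C2 (secured by the terminal reactivity of the bis(silyloxy)diene), O- and not C-alkylation (a five-membered ether against a cyclopropanone), and one face of C10 (the trans-lactone and the Z C4=C5 bond hold C9 and C4 so that only one face is turned to the C3 oxygen).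

**Step 13**
Reactants: 24 6-O-TBS furanone
Product: 25 6-hydroxy furanone (target lacking the C6 acyl group)
Conditions: HF·pyridine, pyridine, THF, 0 °C to rt
Reagents that add atoms: none
Why: Buffered fluoride cleavage of the secondary silyl ether is mild enough for the furanone and the methylene lactone.

**Step 14**
Reactants: 26 (2E)-2-methylbut-2-en-1-ol
Product: 27 [(2R,3R)-2,3-dimethyloxiran-2-yl]methanol
Conditions: Ti(OiPr)4 (cat.), D-(−)-diethyl tartrate (cat.), t-BuOOH, 4 Å MS, CH2Cl2, −20 °C
Reagents that add atoms: tert-butyl hydroperoxide, CC(C)(C)OO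
Why: Sharpless asymmetric epoxidation of the E-allylic alcohol, the D-tartrate directing oxygen to the face that gives the (2R,3R)-epoxy alcohol, with the methyls cis as set by the alkene geometry.

**Step 15**
Reactants: 27 [(2R,3R)-2,3-dimethyloxiran-2-yl]methanol
Product: 28 (2S,3R)-2,3-dimethyloxirane-2-carboxylic acid
Conditions: RuCl3 hydrate (cat.), NaIO4, CCl4/MeCN/H2O, rt
Reagents that add atoms: water, O
Why: Catalytic ruthenium tetroxide oxidation takes the primary alcohol to the acid through the aldehyde hydrate without opening the epoxide (the descriptor at C2 changes only by priority).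

**Step 16**
Reactants: 28 (2S,3R)-2,3-dimethyloxirane-2-carboxylic acid; 25 6-hydroxy furanone
Product: 30 target CNP0258430.2, via mixed anhydride 29 (not isolated)
Conditions: 28, 2,4,6-trichlorobenzoyl chloride, Et3N, toluene, rt; then 25, DMAP, toluene, rt
Reagents that add atoms: none
Why: Yamaguchi esterification, in which DMAP transfers the aliphatic acyl group of the mixed anhydride to the hindered secondary allylic C6 alcohol under conditions that should spare the epoxide and both Michael acceptors.

**Compound list**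

1 | (E)-but-2-enal (crotonaldehyde) | C/C=C/C=O | starting material
2 | nitromethane | C[N+](=O)[O-] | starting material
3 | (3R)-3-methyl-4-nitrobutanal | C[C@@H](C[N+](=O)[O-])CC=O | intermediate
4 | (2R)-4,4-dimethoxy-2-methyl-1-nitrobutane | C[C@@H](C[N+](=O)[O-])CC(OC)OC | intermediate
5 | (2R)-4,4-dimethoxy-2-methylbutanal oxime | C[C@@H](C=NO)CC(OC)OC | intermediate
6 | (2Z)-3-methylpent-2-en-4-yn-1-ol | C#C/C(C)=C\CO | starting material
7 | (2R)-4,4-dimethoxy-2-methylbutanenitrile oxide | C[C@@H](C#[N+][O-])CC(OC)OC | intermediate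
8 | (2Z)-3-{3-[(2R)-4,4-dimethoxybutan-2-yl]-1,2-oxazol-5-yl}but-2-en-1-ol | C[C@@H](c1cc(/C(C)=C\CO)on1)CC(OC)OC | intermediate
9 | (2Z)-3-{3-[(2R)-4,4-dimethoxybutan-2-yl]-1,2-oxazol-5-yl}but-2-enal | C[C@@H](c1cc(/C(C)=C\C=O)on1)CC(OC)OC | intermediate
10 | methyl prop-2-ynoate (methyl propiolate) | C#CC(=O)OC | starting material
11 | methyl (4R,5Z)-6-{3-[(2R)-4,4-dimethoxybutan-2-yl]-1,2-oxazol-5-yl}-4-hydroxyhept-5-en-2-ynoate | C[C@@H](c1cc(/C(C)=C\[C@@H](O)C#CC(=O)OC)on1)CC(OC)OC | intermediate
12 | methyl (4R,5Z)-4-[(tert-butyldimethylsilyl)oxy]-6-{3-[(2R)-4,4-dimethoxybutan-2-yl]-1,2-oxazol-5-yl}hept-5-en-2-ynoate | C[C@@H](c1cc(/C(C)=C\[C@@H](O[Si](C)(C)C(C)(C)C)C#CC(=O)OC)on1)CC(OC)OC | intermediate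
13 | formaldehyde | C=O | starting material
14 | methyl (2E,4R,5Z)-4-[(tert-butyldimethylsilyl)oxy]-2-(diisobutylalumanyl)-6-(Isx)hepta-2,5-dienoate (H and Al cis) | C[C@@H](c1cc(/C(C)=C\[C@@H](O[Si](C)(C)C(C)(C)C)/C=C(\C(=O)OC)[Al](CC(C)C)CC(C)C)on1)CC(OC)OC | intermediate
15 | methyl (2Z,4R,5Z)-4-[(tert-butyldimethylsilyl)oxy]-2-(hydroxymethyl)-6-(Isx)hepta-2,5-dienoate | C[C@@H](c1cc(/C(C)=C\[C@@H](O[Si](C)(C)C(C)(C)C)/C=C(\C(=O)OC)CO)on1)CC(OC)OC | intermediate
16 | methyl (2E,4R,5Z)-2-(bromomethyl)-4-[(tert-butyldimethylsilyl)oxy]-6-(Isx)hepta-2,5-dienoate | C[C@@H](c1cc(/C(C)=C\[C@@H](O[Si](C)(C)C(C)(C)C)/C=C(\C(=O)OC)CBr)on1)CC(OC)OC | intermediate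
17 | methyl (2E,4R,5Z)-2-(bromomethyl)-4-[(tert-butyldimethylsilyl)oxy]-6-{3-[(2R)-4-oxobutan-2-yl]-1,2-oxazol-5-yl}hepta-2,5-dienoate | C[C@@H](c1cc(/C(C)=C\[C@@H](O[Si](C)(C)C(C)(C)C)/C=C(\C(=O)OC)CBr)on1)CC=O | intermediate
18 | macrocyclic hydroxy ester: C1–C10 carbocycle bridged by the 1,2-oxazole (C1=N, C3–O), 4Z, 6-OTBS, free 8-OH, C7 bearing the methyl acrylate unit, C6/C7/C8 as in the target, 10R | O[C@H]1C[C@@H](C)c2cc(on2)/C(C)=C\[C@@H](O[Si](C)(C)C(C)(C)C)[C@@H]1C(=C)C(=O)OC | intermediate
19 | isoxazole-bridged macrolactone: as 18 with the trans-fused 8,12-lactone closed (11(13)-methylene) | C=C1C(=O)O[C@H]2C[C@@H](C)c3cc(on3)/C(C)=C\[C@@H](O[Si](C)(C)C(C)(C)C)[C@H]12 | intermediate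
20 | macrocyclic β-amino enone (1-amino-1-en-3-one), otherwise as 19 | C=C1C(=O)O[C@H]2C[C@@H](C)C(N)=CC(=O)/C(C)=C\[C@@H](O[Si](C)(C)C(C)(C)C)[C@H]12 | intermediate
21 | macrocyclic 1,3-diketone (C1 and C3 ketones), 4Z, 6-OTBS, trans 8,12-lactone, C6/C7/C8 as in the target, C10–H (10R as drawn, epimerisable) | C=C1C(=O)O[C@H]2C[C@@H](C)C(=O)CC(=O)/C(C)=C\[C@@H](O[Si](C)(C)C(C)(C)C)[C@H]12 | intermediate
22 | 1,3-bis(trimethylsilyloxy)-1(10),2-diene of 21 | C=C1C(=O)O[C@H]2CC(C)=C(O[Si](C)(C)C)C=C(O[Si](C)(C)C)/C(C)=C\[C@@H](O[Si](C)(C)C(C)(C)C)[C@H]12 | intermediate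
23 | (10S)-10-bromo-1-oxo-3-(trimethylsilyloxy)-2-ene derived from 22 | C=C1C(=O)O[C@H]2C[C@](C)(Br)C(=O)C=C(O[Si](C)(C)C)/C(C)=C\[C@@H](O[Si](C)(C)C(C)(C)C)[C@H]12 | intermediate
24 | 6-O-TBS furanone: the target with OTBS in place of the C6 ester | C=C1C(=O)O[C@H]2C[C@@]3(C)OC(=CC3=O)/C(C)=C\[C@@H](O[Si](C)(C)C(C)(C)C)[C@H]12 | intermediate
25 | 6-hydroxy furanone: the target with free OH at C6 | C=C1C(=O)O[C@H]2C[C@@]3(C)OC(=CC3=O)/C(C)=C\[C@@H](O)[C@H]12 | intermediate
26 | (2E)-2-methylbut-2-en-1-ol | C/C=C(\C)CO | starting material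
27 | [(2R,3R)-2,3-dimethyloxiran-2-yl]methanol | OC[C@@]1(C)O[C@@H]1C | intermediate
28 | (2S,3R)-2,3-dimethyloxirane-2-carboxylic acid | OC(=O)[C@@]1(C)O[C@@H]1C | intermediate
29 | (2S,3R)-2,3-dimethyloxirane-2-carboxylic 2,4,6-trichlorobenzoic anhydride | O=C(OC(=O)c1c(Cl)cc(Cl)cc1Cl)[C@@]1(C)O[C@@H]1C | intermediate
30 | CNP0258430.2 | C=C1C(=O)O[C@H]2C[C@@]3(C)OC(=CC3=O)/C(C)=C\[C@@H](OC(=O)[C@@]3(C)O[C@@H]3C)[C@H]12 | target

Total steps: 16. Longest linear sequence: 14 (steps 1 to 13, then 16).

**Steps most likely to fail**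

Step 12. The risk is poor facial selectivity at C10 (bromination on the other face, or ionisation of the bromide before closure), with loss of HBr or halogenation at C2 as side paths. The fallback sets out from diketone 21 and returns at 24. The oxygen is put on C10 first and the other C–O bond of the furanone is closed: 21 is converted to 22 as before, and Rubottom oxidation (mCPBA, NaHCO3, CH2Cl2, −20 °C, aqueous work-up) gives the (10R)-10-hydroxy-1,3-diketone F1. Acid (TsOH, benzene, rt) then adds the C10 hydroxyl to the C3 carbonyl and removes water, the classical cyclodehydration of α′-hydroxy-1,3-diketones, to give 24. Because the oxidant keeps the face on which it enters while the bromide route inverts it, the two routes are stereochemically complementary.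

Step 10. The risk is E/Z equilibration of the allylchromium species (leading to the cis-lactone), attack on the wrong C7 face, or oligomerisation instead of ring closure. The fallback sets out from ynoate 12 and returns at 19. The aluminium species 14, made as in step 7, is alkylated with 2-(iodomethyl)-4,4,5,5-tetramethyl-1,3,2-dioxaborolane to give the configurationally stable allylboronate F2. Acetal hydrolysis (LiBF4, wet MeCN) gives the aldehyde F3. Intramolecular allylboration through a closed chair transition state (toluene, 80 °C, high dilution, then CSA) gives 19.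

Step 7. The risk is incomplete regio- or stereocontrol in the hydroalumination, over-reduction of the ester, or poor capture of formaldehyde by the aluminium species. The fallback sets out from 12 and returns at 15. Syn-hydrostannation (Bu3SnH, Pd(PPh3)4, THF) gives the α-stannyl acrylate F4; iododestannylation (I2, CH2Cl2, 0 °C) gives the α-iodo acrylate F5; Stille coupling with (tributylstannyl)methanol (Pd(PPh3)4, toluene, 80 °C) gives 15 with the same double-bond geometry.

**Further compounds**

F1 | step 12 | (10R)-10-hydroxy derivative of diketone 21 (α′-hydroxy-1,3-diketone) | C=C1C(=O)O[C@H]2C[C@@](C)(O)C(=O)CC(=O)/C(C)=C\[C@@H](O[Si](C)(C)C(C)(C)C)[C@H]12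
F2 | step 10 | methyl (2Z,4R,5Z)-4-[(tert-butyldimethylsilyl)oxy]-6-(Isx)-2-[(4,4,5,5-tetramethyl-1,3,2-dioxaborolan-2-yl)methyl]hepta-2,5-dienoate | C[C@@H](c1cc(/C(C)=C\[C@@H](O[Si](C)(C)C(C)(C)C)/C=C(\C(=O)OC)CB2OC(C)(C)C(C)(C)O2)on1)CC(OC)OC
F3 | step 10 | the aldehyde corresponding to F2 (4-oxobutan-2-yl in place of 4,4-dimethoxybutan-2-yl) | C[C@@H](c1cc(/C(C)=C\[C@@H](O[Si](C)(C)C(C)(C)C)/C=C(\C(=O)OC)CB2OC(C)(C)C(C)(C)O2)on1)CC=O
F4 | step 7 | methyl (2E,4R,5Z)-4-[(tert-butyldimethylsilyl)oxy]-6-(Isx)-2-(tributylstannyl)hepta-2,5-dienoate | C[C@@H](c1cc(/C(C)=C\[C@@H](O[Si](C)(C)C(C)(C)C)/C=C(\C(=O)OC)[Sn](CCCC)(CCCC)CCCC)on1)CC(OC)OC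
F5 | step 7 | methyl (2E,4R,5Z)-4-[(tert-butyldimethylsilyl)oxy]-2-iodo-6-(Isx)hepta-2,5-dienoate | C[C@@H](c1cc(/C(C)=C\[C@@H](O[Si](C)(C)C(C)(C)C)/C=C(\C(=O)OC)I)on1)CC(OC)OC
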